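The 18-membered ring is numbered from the secondary amine (N1; stereocentre C2; lactam C4(=O)–N5H; acylated N9 and N15). The route rests on opening the unfunctionalised pentamethylene bridge C10–C14 between N9 and N15 at C11–C12, remote from C2 and the lactam. Ring-closing metathesis of an N9-allyl, N15-but-3-enyl diene makes this bond and closes the macrocycle in one operation without creating or endangering a stereocentre. The diene is an acyclic (S)-β-amino amide built from L-homoserine: N1 carries Boc, C2 a 2-(benzyloxy)ethyl arm (so that one hydrogenation later saturates the bridge and frees the alcohol for a Z-selective Wittig reaction), and both nitrogens their (S)-2-methylbutanoyl groups.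

Key step: step 12

Remark on the chemistry: N-Boc-O-benzyl-L-homoserine and nonyl(triphenyl)phosphonium bromide are taken as purchased, and the Wolff rearrangement is taken to proceed with retention at the migrating carbon, as is usual for amino acid diazoketones.

Step 1
Reactants: 1 tert-butyl (3-bromopropyl)carbamate; 2 prop-2-en-1-amine (allylamine)
Product: 3 tert-butyl [3-(prop-2-en-1-ylamino)propyl]carbamate
Conditions: 2 (5 equiv), K2CO3, MeCN, rt → 40 °C
Reagents that add atoms: none
Why: SN2 amination of a primary bromide; the large excess of allylamine should hold the reaction at monoalkylation, and the Boc carbamate is not nucleophilic under these conditions.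

Step 2
Reactants: 3 tert-butyl [3-(prop-2-en-1-ylamino)propyl]carbamate; 4 (S)-2-methylbutanoic acid
Product: 5 tert-butyl (3-{[(2S)-2-methylbutanoyl](prop-2-en-1-yl)amino}propyl)carbamate
Conditions: N,N'-diisopropylcarbodiimide, HOAt, CH2Cl2, 0 °C → rt
Reagents that add atoms: none
Why: Carbodiimide/HOAt amide coupling acylates the secondary amine through the active ester, and a simple α-branched alkanoic acid has no oxazolone pathway, so the (S)-centre should be retained.

Step 3
Reactants: 5 tert-butyl (3-{[(2S)-2-methylbutanoyl](prop-2-en-1-yl)amino}propyl)carbamate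
Product: 6 (2S)-N-(3-aminopropyl)-2-methyl-N-(prop-2-en-1-yl)butanamide
Conditions: TFA, CH2Cl2, 0 °C → rt; aq. K2CO3 work-up
Reagents that add atoms: none
Why: Acidolytic Boc cleavage (loss of 2-methylpropene and CO2) leaves the tertiary amide and the allyl group untouched; the free base is used at once.

Step 4
Reactants: 7 but-3-en-1-amine; 8 3-bromo-1,1-dimethoxypropane
Product: 9 N-(3,3-dimethoxypropyl)but-3-en-1-amine
Conditions: 7 (3 equiv), K2CO3, MeCN, 60 °C
Reagents that add atoms: none
Why: SN2 amination of the primary bromide with excess primary amine should give the secondary amine, the dimethyl acetal being inert to base.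

Step 5
Reactants: 9 N-(3,3-dimethoxypropyl)but-3-en-1-amine; 4 (S)-2-methylbutanoic acid
Product: 10 (2S)-N-(but-3-en-1-yl)-N-(3,3-dimethoxypropyl)-2-methylbutanamide
Conditions: N,N'-diisopropylcarbodiimide, HOAt, CH2Cl2, 0 °C → rt
Reagents that add atoms: none
Why: Carbodiimide/HOAt amide coupling as in step 2; the acetal survives the neutral, anhydrous conditions.

Step 6
Reactants: 10 (2S)-N-(but-3-en-1-yl)-N-(3,3-dimethoxypropyl)-2-methylbutanamide
Product: 11 (2S)-N-(but-3-en-1-yl)-2-methyl-N-(3-oxopropyl)butanamide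
Conditions: 1 M aq. HCl, THF, rt
Reagents that add atoms: water, O
Why: Acid-catalysed acetal hydrolysis under dilute acid releases the aldehyde without touching the tertiary amide or the terminal olefin; the aldehyde is used without storage.

Step 7
Reactants: 12 N-Boc-O-benzyl-L-homoserine
Product: 14 tert-butyl [(3S)-5-(benzyloxy)-1-diazo-2-oxopentan-3-yl]carbamate, via mixed carbonic anhydride 13 (not isolated)
Conditions: iBuOCOCl, N-methylmorpholine, THF, −15 °C; then CH2N2, Et2O, −15 → 0 °C
Reagents that add atoms: diazomethane, C=[N+]=[N-]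
Why: Mixed-anhydride activation and C-acylation of diazomethane (first stage of the Arndt–Eistert homologation) proceed without racemisation of the urethane-protected amino acid.

Step 8
Reactants: 14 tert-butyl [(3S)-5-(benzyloxy)-1-diazo-2-oxopentan-3-yl]carbamate
Product: 15 (3S)-5-(benzyloxy)-3-[(tert-butoxycarbonyl)amino]pentanoic acid
Conditions: CF3CO2Ag (10 mol%), Et3N, THF/H2O (9:1), −25 °C → rt, dark
Reagents that add atoms: water, O
Why: The silver-catalysed Wolff rearrangement gives a ketene that water traps as the acid; the stereocentre migrates with retention, so the L-homoserine centre becomes C2 (S) of the target.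

Step 9
Reactants: 15 (3S)-5-(benzyloxy)-3-[(tert-butoxycarbonyl)amino]pentanoic acid; 6 (2S)-N-(3-aminopropyl)-2-methyl-N-(prop-2-en-1-yl)butanamide
Product: 16 tert-butyl {(3S)-1-(benzyloxy)-5-[(3-{[(2S)-2-methylbutanoyl](prop-2-en-1-yl)amino}propyl)amino]-5-oxopentan-3-yl}carbamate
Conditions: N,N'-diisopropylcarbodiimide, HOBt, CH2Cl2, 0 °C → rt
Reagents that add atoms: none
Why: Carbodiimide/HOBt amide coupling of an unhindered primary amine with a β-amino acid that has no α-stereocentre is routine and forms the future lactam bond.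

Step 10
Reactants: 16 tert-butyl {(3S)-1-(benzyloxy)-5-[(3-{[(2S)-2-methylbutanoyl](prop-2-en-1-yl)amino}propyl)amino]-5-oxopentan-3-yl}carbamate
Product: 17 (3S)-3-amino-5-(benzyloxy)-N-(3-{[(2S)-2-methylbutanoyl](prop-2-en-1-yl)amino}propyl)pentanamide
Conditions: TFA, CH2Cl2, 0 °C → rt; aq. Na2CO3 work-up
Reagents that add atoms: none
Why: Acidolytic Boc cleavage frees the C2 amine; the benzyl ether, the amides and the olefin are stable to TFA at room temperature.

Step 11
Reactants: 17 (3S)-3-amino-5-(benzyloxy)-N-(3-{[(2S)-2-methylbutanoyl](prop-2-en-1-yl)amino}propyl)pentanamide; 11 (2S)-N-(but-3-en-1-yl)-2-methyl-N-(3-oxopropyl)butanamide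
Product: 20 tert-butyl (3-{but-3-en-1-yl[(2S)-2-methylbutanoyl]amino}propyl){(3S)-1-(benzyloxy)-5-[(3-{[(2S)-2-methylbutanoyl](prop-2-en-1-yl)amino}propyl)amino]-5-oxopentan-3-yl}carbamate, via aldimine 18 (not isolated), via secondary amine 19 (not isolated)
Conditions: CH2Cl2, rt; NaBH(OAc)3, rt; then Boc2O, Et3N, rt
Reagents that add atoms: di-tert-butyl dicarbonate, CC(C)(C)OC(=O)OC(=O)OC(C)(C)C
Why: Reductive amination through the preformed aldimine with NaBH(OAc)3 should stop at monoalkylation of the α-branched amine, and carbamoylation with Boc2O in the same flask traps the secondary amine as the N1 carbamate without touching the amide N–H groups.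

Step 12
Reactants: 20 tert-butyl (3-{but-3-en-1-yl[(2S)-2-methylbutanoyl]amino}propyl){(3S)-1-(benzyloxy)-5-[(3-{[(2S)-2-methylbutanoyl](prop-2-en-1-yl)amino}propyl)amino]-5-oxopentan-3-yl}carbamate
Product: 21 tert-butyl (2S)-2-[2-(benzyloxy)ethyl]-9,15-bis[(2S)-2-methylbutanoyl]-4-oxo-1,5,9,15-tetraazacyclooctadec-11-ene-1-carboxylate (E/Z mixture)
Conditions: (H2IMes)(PCy3)Cl2Ru=CHPh (second-generation Grubbs catalyst, 10 mol% in two portions), 1,4-benzoquinone (20 mol%), CH2Cl2 (1 mM), reflux
Reagents that add atoms: none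
Why: The ruthenium benzylidene exchanges onto one terminal olefin, and the resulting alkylidene engages the other through ruthenacyclobutane formation and cycloreversion, releasing ethene and forming C11=C12. The closest known reaction type is macrocyclic ring-closing metathesis of amide-containing α,ω-dienes to macrolactams. The 18-membered ring closes end to end between the allyl terminus on N9 and the butenyl terminus on N15; no smaller ring can compete because the substrate holds only these two olefins. No stereocentre is formed, and the geometry of the new alkene is irrelevant because step 13 removes it. The selectivity that matters is cyclisation over oligomerisation, which is secured by 1 mM dilution, portionwise catalyst addition, two unhindered monosubstituted olefins and the turn-inducing tertiary amides and carbamate. Benzoquinone suppresses ruthenium hydride migration of the N-allyl double bond, and the Boc group keeps N1 from binding ruthenium.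

Step 13
Reactants: 21 tert-butyl (2S)-2-[2-(benzyloxy)ethyl]-9,15-bis[(2S)-2-methylbutanoyl]-4-oxo-1,5,9,15-tetraazacyclooctadec-11-ene-1-carboxylate
Product: 22 tert-butyl (2S)-2-(2-hydroxyethyl)-9,15-bis[(2S)-2-methylbutanoyl]-4-oxo-1,5,9,15-tetraazacyclooctadecane-1-carboxylate
Conditions: H2 (3 bar), Pd(OH)2/C, EtOH, rt
Reagents that add atoms: none
Why: Heterogeneous catalytic hydrogenation saturates the disubstituted ring alkene and hydrogenolyses the benzyl ether in the same operation, while the carbamate and the amides are inert.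

Step 14
Reactants: 22 tert-butyl (2S)-2-(2-hydroxyethyl)-9,15-bis[(2S)-2-methylbutanoyl]-4-oxo-1,5,9,15-tetraazacyclooctadecane-1-carboxylate
Product: 23 tert-butyl (2S)-9,15-bis[(2S)-2-methylbutanoyl]-4-oxo-2-(2-oxoethyl)-1,5,9,15-tetraazacyclooctadecane-1-carboxylate
Conditions: Dess–Martin periodinane, pyridine, CH2Cl2, 0 °C → rt
Reagents that add atoms: none
Why: Dess–Martin oxidation stops at the aldehyde under buffered conditions; the new carbonyl has no α-stereocentre, and the crude aldehyde is used directly.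

Step 15
Reactants: 23 tert-butyl (2S)-9,15-bis[(2S)-2-methylbutanoyl]-4-oxo-2-(2-oxoethyl)-1,5,9,15-tetraazacyclooctadecane-1-carboxylate; 24 nonyl(triphenyl)phosphonium bromide
Product: 26 tert-butyl (2S)-9,15-bis[(2S)-2-methylbutanoyl]-4-oxo-2-[(2Z)-undec-2-en-1-yl]-1,5,9,15-tetraazacyclooctadecane-1-carboxylate, via nonylidene(triphenyl)phosphorane 25 (not isolated)
Conditions: 24 (3 equiv), NaN(SiMe3)2 (2.8 equiv), THF, 0 °C; then 23, −78 °C → rt
Reagents that add atoms: none
Why: Wittig olefination with a lithium-free unstabilised ylide proceeds through the kinetically favoured cis-oxaphosphetane to the Z-olefin; addition at −78 °C should outrun enolisation, and excess ylide should reopen any hydroxylactam tautomer of the aldehyde.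

Step 16
Reactants: 26 tert-butyl (2S)-9,15-bis[(2S)-2-methylbutanoyl]-4-oxo-2-[(2Z)-undec-2-en-1-yl]-1,5,9,15-tetraazacyclooctadecane-1-carboxylate
Product: 27 (2S)-9,15-bis[(2S)-2-methylbutanoyl]-2-[(2Z)-undec-2-en-1-yl]-1,5,9,15-tetraazacyclooctadecan-4-one (CNP0302576.1)
Conditions: TFA, CH2Cl2, 0 °C; aq. NaHCO3 work-up
Reagents that add atoms: none
Why: Acidolytic Boc cleavage liberates N1; the isolated Z-olefin and the amides are stable to cold TFA, so the target should be obtained after basic work-up.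

Compound list
1 | tert-butyl (3-bromopropyl)carbamate | CC(C)(C)OC(=O)NCCCBr | starting material
2 | prop-2-en-1-amine (allylamine) | C=CCN | starting material
3 | tert-butyl [3-(prop-2-en-1-ylamino)propyl]carbamate | C=CCNCCCNC(=O)OC(C)(C)C | intermediate
4 | (S)-2-methylbutanoic acid | CC[C@H](C)C(=O)O | starting material
5 | tert-butyl (3-{[(2S)-2-methylbutanoyl](prop-2-en-1-yl)amino}propyl)carbamate | C=CCN(C(=O)[C@@H](C)CC)CCCNC(=O)OC(C)(C)C | intermediate
6 | (2S)-N-(3-aminopropyl)-2-methyl-N-(prop-2-en-1-yl)butanamide | C=CCN(C(=O)[C@@H](C)CC)CCCN | intermediate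
7 | but-3-en-1-amine | C=CCCN | starting material
8 | 3-bromo-1,1-dimethoxypropane | COC(OC)CCBr | starting material
9 | N-(3,3-dimethoxypropyl)but-3-en-1-amine | C=CCCNCCC(OC)OC | intermediate
10 | (2S)-N-(but-3-en-1-yl)-N-(3,3-dimethoxypropyl)-2-methylbutanamide | C=CCCN(C(=O)[C@@H](C)CC)CCC(OC)OC | intermediate
11 | (2S)-N-(but-3-en-1-yl)-2-methyl-N-(3-oxopropyl)butanamide | C=CCCN(C(=O)[C@@H](C)CC)CCC=O | intermediate
12 | N-Boc-O-benzyl-L-homoserine, (2S)-4-(benzyloxy)-2-[(tert-butoxycarbonyl)amino]butanoic acid | CC(C)(C)OC(=O)N[C@@H](CCOCc1ccccc1)C(=O)O | starting material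
13 | mixed anhydride of 12 with isobutyl hydrogen carbonate | CC(C)COC(=O)OC(=O)[C@H](CCOCc1ccccc1)NC(=O)OC(C)(C)C | intermediate
14 | tert-butyl [(3S)-5-(benzyloxy)-1-diazo-2-oxopentan-3-yl]carbamate | CC(C)(C)OC(=O)N[C@@H](CCOCc1ccccc1)C(=O)C=[N+]=[N-] | intermediate
15 | (3S)-5-(benzyloxy)-3-[(tert-butoxycarbonyl)amino]pentanoic acid | CC(C)(C)OC(=O)N[C@@H](CCOCc1ccccc1)CC(=O)O | intermediate
16 | tert-butyl {(3S)-1-(benzyloxy)-5-[(3-{[(2S)-2-methylbutanoyl](prop-2-en-1-yl)amino}propyl)amino]-5-oxopentan-3-yl}carbamate | CC(C)(C)OC(=O)N[C@@H](CCOCc1ccccc1)CC(=O)NCCCN(CC=C)C(=O)[C@@H](C)CC | intermediate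
17 | (3S)-3-amino-5-(benzyloxy)-N-(3-{[(2S)-2-methylbutanoyl](prop-2-en-1-yl)amino}propyl)pentanamide | N[C@@H](CCOCc1ccccc1)CC(=O)NCCCN(CC=C)C(=O)[C@@H](C)CC | intermediate
18 | aldimine from the C2 amine of 17 and aldehyde 11 | C=CCCN(C(=O)[C@@H](C)CC)CC/C=N/[C@@H](CCOCc1ccccc1)CC(=O)NCCCN(CC=C)C(=O)[C@@H](C)CC | intermediate
19 | (3S)-5-(benzyloxy)-3-[(3-{but-3-en-1-yl[(2S)-2-methylbutanoyl]amino}propyl)amino]-N-(3-{[(2S)-2-methylbutanoyl](prop-2-en-1-yl)amino}propyl)pentanamide | C=CCCN(C(=O)[C@@H](C)CC)CCCN[C@@H](CCOCc1ccccc1)CC(=O)NCCCN(CC=C)C(=O)[C@@H](C)CC | intermediate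
20 | tert-butyl (3-{but-3-en-1-yl[(2S)-2-methylbutanoyl]amino}propyl){(3S)-1-(benzyloxy)-5-[(3-{[(2S)-2-methylbutanoyl](prop-2-en-1-yl)amino}propyl)amino]-5-oxopentan-3-yl}carbamate (metathesis precursor) | C=CCN(C(=O)[C@@H](C)CC)CCCNC(=O)C[C@H](CCOCc1ccccc1)N(C(=O)OC(C)(C)C)CCCN(C(=O)[C@@H](C)CC)CCC=C | intermediate
21 | tert-butyl (2S)-2-[2-(benzyloxy)ethyl]-9,15-bis[(2S)-2-methylbutanoyl]-4-oxo-1,5,9,15-tetraazacyclooctadec-11-ene-1-carboxylate (E/Z mixture, metathesis product) | c1ccccc1COCC[C@H]2CC(=O)NCCCN(C(=O)[C@@H](C)CC)CC=CCCN(C(=O)[C@@H](C)CC)CCCN2C(=O)OC(C)(C)C | intermediate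
22 | tert-butyl (2S)-2-(2-hydroxyethyl)-9,15-bis[(2S)-2-methylbutanoyl]-4-oxo-1,5,9,15-tetraazacyclooctadecane-1-carboxylate | OCC[C@H]1CC(=O)NCCCN(C(=O)[C@@H](C)CC)CCCCCN(C(=O)[C@@H](C)CC)CCCN1C(=O)OC(C)(C)C | intermediate
23 | tert-butyl (2S)-9,15-bis[(2S)-2-methylbutanoyl]-4-oxo-2-(2-oxoethyl)-1,5,9,15-tetraazacyclooctadecane-1-carboxylate | O=CC[C@H]1CC(=O)NCCCN(C(=O)[C@@H](C)CC)CCCCCN(C(=O)[C@@H](C)CC)CCCN1C(=O)OC(C)(C)C | intermediate
24 | nonyl(triphenyl)phosphonium bromide | CCCCCCCCC[P+](c1ccccc1)(c1ccccc1)c1ccccc1.[Br-] | starting material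
25 | nonylidene(triphenyl)phosphorane | CCCCCCCCC=P(c1ccccc1)(c1ccccc1)c1ccccc1 | intermediate
26 | tert-butyl (2S)-9,15-bis[(2S)-2-methylbutanoyl]-4-oxo-2-[(2Z)-undec-2-en-1-yl]-1,5,9,15-tetraazacyclooctadecane-1-carboxylate | CCCCCCCC/C=C\C[C@H]1CC(=O)NCCCN(C(=O)[C@@H](C)CC)CCCCCN(C(=O)[C@@H](C)CC)CCCN1C(=O)OC(C)(C)C | intermediate
27 | (2S)-9,15-bis[(2S)-2-methylbutanoyl]-2-[(2Z)-undec-2-en-1-yl]-1,5,9,15-tetraazacyclooctadecan-4-one | CCCCCCCC/C=C\C[C@H]1CC(=O)NCCCN(C(=O)[C@@H](C)CC)CCCCCN(C(=O)[C@@H](C)CC)CCCN1 | target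

Total step count: 16.
Longest linear sequence: 11 steps (steps 1–3, then 9–16).

Steps most likely to fail

Step 12 (ring-closing metathesis). Intermolecular metathesis could outrun end-to-end closure and give oligomers, or ruthenium hydride species could move the N-allyl double bond into conjugation with nitrogen before closure. The fallback reverses the order of the two fragment unions, so that metathesis is intermolecular and the ring is closed at the N1–C18 bond. It sets out from 16 and 10 and comes back at 21. Cross-metathesis of 16 with an excess of 10 ((H2IMes)(PCy3)Cl2Ru=CHPh, CH2Cl2, 40 °C) should give the linear alkene acetal F1. Aqueous TFA in CH2Cl2 then removes the Boc group and the acetal together to give the amino aldehyde F2, held as its trifluoroacetate. Intramolecular reductive amination under high dilution (NaBH(OAc)3, iPr2NEt, CH2Cl2, 1 mM) should close the ring to the macrocyclic secondary amine F3, and Boc2O/Et3N converts it into 21.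

Step 15 (Wittig olefination). The basic ylide could enolise the aldehyde and trigger β-elimination of the N1 carbamate, which would open the ring, or the olefination could leak to the E-isomer. The fallback sets the geometry by palladium chemistry under non-basic olefination conditions. It sets out from 23 and comes back at 26. Ramirez olefination (CBr4, PPh3, CH2Cl2, 0 °C) should give the gem-dibromoalkene F4. Palladium-catalysed hydrogenolysis of the bromine trans to the chain (Bu3SnH, Pd(PPh3)4, toluene, rt) should give the (Z)-bromoalkene F5. Negishi coupling with C8H17ZnBr (Pd(PPh3)4, THF, rt) proceeds with retention and gives 26.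

Step 11 (reductive alkylation and carbamoylation in one flask). The primary amine could be alkylated twice, the aldimine could be diverted into a cyclic aminal with the neighbouring amide N–H, or carbamoylation of the hindered secondary amine could stall. The fallback replaces reductive amination by sulfonamide alkylation, which cannot over-alkylate. It sets out from 17 and 11 and comes back at 19, which is then isolated and treated with Boc2O/Et3N to give 20. Aldehyde 11 is reduced (NaBH4, MeOH, 0 °C) to the alcohol F6. Amine 17 is converted with 2-nitrobenzenesulfonyl chloride (Et3N, CH2Cl2) into the sulfonamide F7. Mitsunobu N-alkylation of F7 with F6 (PPh3, diisopropyl azodicarboxylate, THF) should give the N-alkyl sulfonamide F8, and thiolysis (PhSH, K2CO3, DMF) releases 19.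

Further compounds
F1 | step 12 | tert-butyl [(3S)-1-(benzyloxy)-5-({3-[{5-[(3,3-dimethoxypropyl)((2S)-2-methylbutanoyl)amino]pent-2-en-1-yl}((2S)-2-methylbutanoyl)amino]propyl}amino)-5-oxopentan-3-yl]carbamate | CC(C)(C)OC(=O)N[C@@H](CCOCc1ccccc1)CC(=O)NCCCN(C(=O)[C@@H](C)CC)CC=CCCN(C(=O)[C@@H](C)CC)CCC(OC)OC
F2 | step 12 | (3S)-3-amino-5-(benzyloxy)-N-{3-[{5-[((2S)-2-methylbutanoyl)(3-oxopropyl)amino]pent-2-en-1-yl}((2S)-2-methylbutanoyl)amino]propyl}pentanamide | N[C@@H](CCOCc1ccccc1)CC(=O)NCCCN(C(=O)[C@@H](C)CC)CC=CCCN(C(=O)[C@@H](C)CC)CCC=O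
F3 | step 12 | (2S)-2-[2-(benzyloxy)ethyl]-9,15-bis[(2S)-2-methylbutanoyl]-1,5,9,15-tetraazacyclooctadec-11-en-4-one | c1ccccc1COCC[C@H]2CC(=O)NCCCN(C(=O)[C@@H](C)CC)CC=CCCN(C(=O)[C@@H](C)CC)CCCN2
F4 | step 15 | tert-butyl (2S)-2-(3,3-dibromoprop-2-en-1-yl)-9,15-bis[(2S)-2-methylbutanoyl]-4-oxo-1,5,9,15-tetraazacyclooctadecane-1-carboxylate | BrC(Br)=CC[C@H]1CC(=O)NCCCN(C(=O)[C@@H](C)CC)CCCCCN(C(=O)[C@@H](C)CC)CCCN1C(=O)OC(C)(C)C
F5 | step 15 | tert-butyl (2S)-2-[(2Z)-3-bromoprop-2-en-1-yl]-9,15-bis[(2S)-2-methylbutanoyl]-4-oxo-1,5,9,15-tetraazacyclooctadecane-1-carboxylate | Br/C=C\C[C@H]1CC(=O)NCCCN(C(=O)[C@@H](C)CC)CCCCCN(C(=O)[C@@H](C)CC)CCCN1C(=O)OC(C)(C)C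
F6 | step 11 | (2S)-N-(but-3-en-1-yl)-N-(3-hydroxypropyl)-2-methylbutanamide | C=CCCN(C(=O)[C@@H](C)CC)CCCO
F7 | step 11 | (3S)-5-(benzyloxy)-N-(3-{[(2S)-2-methylbutanoyl](prop-2-en-1-yl)amino}propyl)-3-[(2-nitrophenyl)sulfonylamino]pentanamide | O=S(=O)(N[C@@H](CCOCc1ccccc1)CC(=O)NCCCN(CC=C)C(=O)[C@@H](C)CC)c1ccccc1[N+](=O)[O-]
F8 | step 11 | (3S)-5-(benzyloxy)-3-[(3-{but-3-en-1-yl[(2S)-2-methylbutanoyl]amino}propyl)(2-nitrophenylsulfonyl)amino]-N-(3-{[(2S)-2-methylbutanoyl](prop-2-en-1-yl)amino}propyl)pentanamide | C=CCCN(C(=O)[C@@H](C)CC)CCCN([C@@H](CCOCc1ccccc1)CC(=O)NCCCN(CC=C)C(=O)[C@@H](C)CC)S(=O)(=O)c1ccccc1[N+](=O)[O-]
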